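The butenolide is taken apart at its ring oxygen first. O1 of the 4-methyl-5-ylidenefuran-2(5H)-one ring is read as a Baeyer–Villiger-inserted atom. C2 (lactone carbonyl) and C5 (ylidene carbon) were then once directly bonded, as the two carbons of a ketene-type cumulene, and C3H=C4(CH3) is simply propyne. The key step is therefore a keteniminium–alkyne [2+2] cycloaddition. It joins propyne to a fully elaborated, silyl-protected C22 labdane β-silyloxy amide and makes C2–C3 and C4–C5 at once as a 3-methylcyclobutenone. Ring expansion and loss of silanol then give the (Z)-ylidene butenolide. The decalin comes from (+)-larixol, whose 6α-OH delivers the C18 oxygen by 1,5-hydrogen transfer.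

Key step: step 10

Assumption: (+)-larixol is taken as a commercial chiral-pool diterpenoid. C15 and the side-chain-bearing carbon of the four- or five-membered ring are carried as epimer mixtures, because both become sp2 in step 12. Labdane numbering is used for the terpenoid part.

Step 1
Reactants: 1 (+)-larixol
Product: 2 (13S)-8α,17-epoxylabd-14-ene-6α,13-diol
Conditions: mCPBA, NaHCO3, CH2Cl2, 0 °C
Reagents that add atoms: mCPBA OOC(=O)c1cccc(Cl)c1
Why: Prilezhaev epoxidation, in which the 1,1-disubstituted C8=C17 alkene is far more nucleophilic than the vinyl group and the peracid should approach from the α face because the β face is screened by the axial C10 methyl, which sets C8 with oxygen on the α side.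

Step 2
Reactants: 2 (13S)-8α,17-epoxylabd-14-ene-6α,13-diol
Product: 4 8α,17-epoxy-6α-hydroxy-14,15-dinorlabdan-13-one, via side-chain triol 3 (not isolated)
Conditions: OsO4 (cat.), NaIO4, 2,6-lutidine, dioxane–H2O, rt
Reagents that add atoms: none
Why: Lemieux–Johnson dihydroxylation/periodate cleavage, in which the vinyl carbinol becomes a 13,14,15-triol whose two glycol C–C bonds are cut to leave the C13 methyl ketone, while the isolated 6α-OH and the buffered epoxide should stay untouched.

Step 3
Reactants: 4 8α,17-epoxy-6α-hydroxy-14,15-dinorlabdan-13-one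
Product: 5 6α,18:8α,17-diepoxy-14,15-dinorlabdan-13-one
Conditions: PhI(OAc)2, I2, cyclohexane–CH2Cl2, visible light, rt
Reagents that add atoms: none
Why: Suárez hypoiodite reaction, in which the equatorial 6α-alkoxy radical and the equatorial 4α-methyl (C18) lie on parallel peri bonds about 2.5 Å apart, so 1,5-hydrogen transfer, iodination and ring closure should give the tetrahydrofuran, distinguish the geminal methyls and thereby set C4.

Step 4
Reactants: 5 6α,18:8α,17-diepoxy-14,15-dinorlabdan-13-one
Product: 6 8α,17-epoxy-13-oxo-14,15-dinorlabdan-18,6α-olide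
Conditions: RuCl3·xH2O (cat.), NaIO4, CCl4–MeCN–H2O, rt
Reagents that add atoms: sodium periodate [Na+].[O-]I(=O)(=O)=O
Why: Catalytic RuO4 oxidation of an ether to a lactone, which should take the accessible O–CH2 (C18) rather than the hindered O–CH (C6) and meets no alkene at this stage.

Step 5
Reactants: 6 8α,17-epoxy-13-oxo-14,15-dinorlabdan-18,6α-olide; 7 triethyl phosphonoacetate
Product: 8 ethyl (13E)-8α,17-epoxylabd-13-en-18,6α-olid-15-oate
Conditions: NaH, THF, 0 °C → reflux; chromatographic removal of the minor 13Z isomer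
Reagents that add atoms: triethyl phosphonoacetate (7) CCOC(=O)CP(=O)(OCC)OCC
Why: Horner–Wadsworth–Emmons olefination of a methyl ketone, which should favour the E enoate (ester anti to the larger CH2 branch) and so sets the C13=C14 geometry, while the lactone (quaternary α-carbon) and the epoxide are inert to the stabilised anion.

Step 6
Reactants: 8 ethyl (13E)-8α,17-epoxylabd-13-en-18,6α-olid-15-oate
Product: 9 (13E)-labd-13-ene-6α,8α,15,18-tetraol
Conditions: LiAlH4, THF, 0 °C → reflux; aq NaOH work-up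
Reagents that add atoms: none
Why: Global hydride reduction, in which the enoate gives the allylic alcohol, the lactone gives the 6α,18-diol and hydride opens the spiro-epoxide at its CH2 terminus, so that the C8–O bond is kept and 8α-OH/8β-CH3 results.

Step 7
Reactants: 9 (13E)-labd-13-ene-6α,8α,15,18-tetraol
Product: 10 (13E)-6α,8α,18-trihydroxylabd-13-en-15-al
Conditions: activated MnO2, acetone–CH2Cl2, rt
Reagents that add atoms: none
Why: MnO2 oxidation is selective for the allylic alcohol, so the neopentyl primary, the secondary and the tertiary hydroxyl groups should be left alone and the E alkene retained.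

Step 8
Reactants: 10 (13E)-6α,8α,18-trihydroxylabd-13-en-15-al; 11 N,N-dimethylacetamide
Product: 12 (13E)-15-[(dimethylcarbamoyl)methyl]labd-13-ene-6α,8α,15,18-tetraol (C15 epimers)
Conditions: LDA and 11 (about 6 equiv each), THF, −78 °C; then 10; aq NH4Cl
Reagents that add atoms: N,N-dimethylacetamide (11) CC(=O)N(C)C
Why: Aldol addition of a hard lithium amide enolate, which should add 1,2 to the β,β-disubstituted enal faster than any alkoxide-mediated side reaction at −78 °C, the excess enolate covering the three free hydroxyl groups and the new C15 centre being erased later.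

Step 9
Reactants: 12 (13E)-15-[(dimethylcarbamoyl)methyl]labd-13-ene-6α,8α,15,18-tetraol
Product: 13 6,8,15,18-tetrakis-O-TBS ether of 12
Conditions: TBSOTf (excess), 2,6-lutidine, CH2Cl2, 0 °C → rt
Reagents that add atoms: TBSOTf CC(C)(C)[Si](C)(C)OS(=O)(=O)C(F)(F)F
Why: Silyl triflate silylation is strong enough to cap the primary, both secondary and the hindered tertiary 8α-hydroxyl group in one operation, and it gives ethers that neither participate at an activated amide nor suffer in the oxidation to come.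

Step 10
Reactants: 13 6,8,15,18-tetrakis-O-TBS ether of 12; 14 propyne
Product: 17 4-[(13E)-6α,8α,15,18-tetrakis(TBS-oxy)labd-13-en-15-yl]-3-methylcyclobut-2-en-1-one, via keteniminium triflate 15 (not isolated), via cyclobuteniminium triflate 16 (not isolated)
Conditions: Tf2O, 2,4,6-collidine, propyne (large excess, condensed), CH2Cl2, −30 → 35 °C, sealed tube; then aq NaHCO3, rt
Reagents that add atoms: propyne (14) CC#C; water O
Why: O-Triflation of the amide and loss of an α-proton to collidine give keteniminium ion 15, whose central carbon is attacked by the terminal carbon of propyne while positive charge builds up on the methyl-bearing alkyne carbon, which closes onto the enamine carbon to give salt 16, and mild hydrolysis then frees the enone. The closest known reaction type is the keteniminium–alkyne [2+2] cycloaddition that leads to cyclobutenones. The four-membered ring is closed in this intermolecular, asynchronous [2+2] mode, both new σ-bonds arising in the same operation. The one new stereocentre (ring C4) is not controlled and needs no control, because it becomes sp2 in step 12. The step needs regioselectivity, secured by the Markovnikov polarisation of the terminal alkyne (CH to the C=N+ carbon, C–CH3 to the side-chain carbon), and chemoselectivity over the C13=C14 alkene, secured by its trisubstitution, by the one-carbon tether that forbids an intramolecular [2+2] and by the excess of propyne. Enolisation of 16 or 17 would create a cyclobutadiene, so the β-silyloxy group should be safe once the ring has formed.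

Step 11
Reactants: 17 4-[(13E)-6α,8α,15,18-tetrakis(TBS-oxy)labd-13-en-15-yl]-3-methylcyclobut-2-en-1-one
Product: 18 5-[(13E)-6α,8α,15,18-tetrakis(TBS-oxy)labd-13-en-15-yl]-4-methylfuran-2(5H)-one
Conditions: 30% aq H2O2, AcOH–THF, 0 °C
Reagents that add atoms: hydrogen peroxide OO
Why: Baeyer–Villiger ring expansion of a strained four-membered ketone, in which the secondary allylic sp3 carbon should migrate in preference to the vinylic carbon and so place the oxygen between the carbonyl and the side-chain carbon, while the nucleophilic oxidant should leave the isolated trisubstituted alkene alone.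

Step 12
Reactants: 18 5-[(13E)-6α,8α,15,18-tetrakis(TBS-oxy)labd-13-en-15-yl]-4-methylfuran-2(5H)-one
Product: 19 (5Z)-5-[(13E)-6α,8α,18-tris(TBS-oxy)labd-13-en-15-ylidene]-4-methylfuran-2(5H)-one
Conditions: DBU, CH2Cl2, 0 °C → rt
Reagents that add atoms: none
Why: E1cB elimination, in which DBU removes the acidic γ-proton of the butenolide and the furanolate expels the C15 silanolate, all epimers converging on the Z alkene because the E isomer would press the chain against the ring C4 methyl.

Step 13
Reactants: 19 (5Z)-5-[(13E)-6α,8α,18-tris(TBS-oxy)labd-13-en-15-ylidene]-4-methylfuran-2(5H)-one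
Product: 20 (5Z)-5-[(13E)-6α,8α,18-trihydroxylabd-13-en-15-ylidene]-4-methylfuran-2(5H)-one (CNP0126806.1)
Conditions: HF·pyridine, pyridine–THF, 0 °C → rt
Reagents that add atoms: none
Why: Fluoride-driven desilylation under buffered, non-basic conditions should free all three hydroxyl groups without opening the enol lactone, isomerising the dienyl system or dehydrating the tertiary alcohol.

Compound list
1 | (+)-larixol, (13S)-labda-8(17),14-diene-6α,13-diol | C=C[C@@](C)(O)CC[C@@H]1[C@@]2(C)CCCC(C)(C)[C@@H]2[C@@H](O)CC1=C | starting material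
2 | (13S)-8α,17-epoxylabd-14-ene-6α,13-diol | C=C[C@@](C)(O)CC[C@@H]1[C@@]2(C)CCCC(C)(C)[C@@H]2[C@@H](O)C[C@]13CO3 | intermediate
3 | 8α,17-epoxylabdane-6α,13,14,15-tetraol (C14 epimers, not isolated) | OCC(O)[C@@](C)(O)CC[C@@H]1[C@@]2(C)CCCC(C)(C)[C@@H]2[C@@H](O)C[C@]13CO3 | intermediate
4 | 8α,17-epoxy-6α-hydroxy-14,15-dinorlabdan-13-one | CC(=O)CC[C@@H]1[C@@]2(C)CCCC(C)(C)[C@@H]2[C@@H](O)C[C@]13CO3 | intermediate
5 | 6α,18:8α,17-diepoxy-14,15-dinorlabdan-13-one | CC(=O)CC[C@@H]1[C@@]2(C)CCC[C@@](C)(CO4)[C@@H]2[C@@H]4C[C@]13CO3 | intermediate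
6 | 8α,17-epoxy-13-oxo-14,15-dinorlabdan-18,6α-olide | CC(=O)CC[C@@H]1[C@@]2(C)CCC[C@@](C)(C(=O)O4)[C@@H]2[C@@H]4C[C@]13CO3 | intermediate
7 | triethyl phosphonoacetate | CCOC(=O)CP(=O)(OCC)OCC | starting material
8 | ethyl (13E)-8α,17-epoxylabd-13-en-18,6α-olid-15-oate | CCOC(=O)/C=C(\C)CC[C@@H]1[C@@]2(C)CCC[C@@](C)(C(=O)O4)[C@@H]2[C@@H]4C[C@]13CO3 | intermediate
9 | (13E)-labd-13-ene-6α,8α,15,18-tetraol | OC/C=C(\C)CC[C@@H]1[C@@]2(C)CCC[C@@](C)(CO)[C@@H]2[C@@H](O)C[C@@]1(C)O | intermediate
10 | (13E)-6α,8α,18-trihydroxylabd-13-en-15-al | O=C/C=C(\C)CC[C@@H]1[C@@]2(C)CCC[C@@](C)(CO)[C@@H]2[C@@H](O)C[C@@]1(C)O | intermediate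
11 | N,N-dimethylacetamide | CC(=O)N(C)C | starting material
12 | (13E)-15-[(dimethylcarbamoyl)methyl]labd-13-ene-6α,8α,15,18-tetraol (C15 epimers) | CN(C)C(=O)CC(O)/C=C(\C)CC[C@@H]1[C@@]2(C)CCC[C@@](C)(CO)[C@@H]2[C@@H](O)C[C@@]1(C)O | intermediate
13 | 6,8,15,18-tetrakis-O-TBS ether of 12 | CN(C)C(=O)CC(O[Si](C)(C)C(C)(C)C)/C=C(\C)CC[C@@H]1[C@@]2(C)CCC[C@@](C)(CO[Si](C)(C)C(C)(C)C)[C@@H]2[C@@H](O[Si](C)(C)C(C)(C)C)C[C@@]1(C)O[Si](C)(C)C(C)(C)C | intermediate
14 | propyne | CC#C | starting material
15 | N,N-dimethylketeniminium triflate derived from 13 (not isolated) | C[N+](C)=C=CC(O[Si](C)(C)C(C)(C)C)/C=C(\C)CC[C@@H]1[C@@]2(C)CCC[C@@](C)(CO[Si](C)(C)C(C)(C)C)[C@@H]2[C@@H](O[Si](C)(C)C(C)(C)C)C[C@@]1(C)O[Si](C)(C)C(C)(C)C.[O-]S(=O)(=O)C(F)(F)F | intermediate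
16 | 3-methyl-4-substituted cyclobut-2-en-1-ylidene dimethyliminium triflate (not isolated) | C[N+](C)=C1C=C(C)C1C(O[Si](C)(C)C(C)(C)C)/C=C(\C)CC[C@@H]1[C@@]2(C)CCC[C@@](C)(CO[Si](C)(C)C(C)(C)C)[C@@H]2[C@@H](O[Si](C)(C)C(C)(C)C)C[C@@]1(C)O[Si](C)(C)C(C)(C)C.[O-]S(=O)(=O)C(F)(F)F | intermediate
17 | 4-[(13E)-6α,8α,15,18-tetrakis(TBS-oxy)labd-13-en-15-yl]-3-methylcyclobut-2-en-1-one (epimers at ring C4 and C15) | O=C1C=C(C)C1C(O[Si](C)(C)C(C)(C)C)/C=C(\C)CC[C@@H]1[C@@]2(C)CCC[C@@](C)(CO[Si](C)(C)C(C)(C)C)[C@@H]2[C@@H](O[Si](C)(C)C(C)(C)C)C[C@@]1(C)O[Si](C)(C)C(C)(C)C | intermediate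
18 | 5-[(13E)-6α,8α,15,18-tetrakis(TBS-oxy)labd-13-en-15-yl]-4-methylfuran-2(5H)-one (epimers at ring C5 and C15) | CC1=CC(=O)OC1C(O[Si](C)(C)C(C)(C)C)/C=C(\C)CC[C@@H]1[C@@]2(C)CCC[C@@](C)(CO[Si](C)(C)C(C)(C)C)[C@@H]2[C@@H](O[Si](C)(C)C(C)(C)C)C[C@@]1(C)O[Si](C)(C)C(C)(C)C | intermediate
19 | (5Z)-5-[(13E)-6α,8α,18-tris(TBS-oxy)labd-13-en-15-ylidene]-4-methylfuran-2(5H)-one | CC1=CC(=O)O/C1=C\C=C(/C)CC[C@@H]1[C@@]2(C)CCC[C@@](C)(CO[Si](C)(C)C(C)(C)C)[C@@H]2[C@@H](O[Si](C)(C)C(C)(C)C)C[C@@]1(C)O[Si](C)(C)C(C)(C)C | intermediate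
20 | (5Z)-5-[(13E)-6α,8α,18-trihydroxylabd-13-en-15-ylidene]-4-methylfuran-2(5H)-one, CNP0126806.1 | CC1=CC(=O)O/C1=C\C=C(/C)CC[C@@H]1[C@@]2(C)CCC[C@@](C)(CO)[C@@H]2[C@@H](O)C[C@@]1(C)O | target

Total step count: 13. Longest linear sequence: 13 (from 1).

Steps most likely to fail

Step 10. The activated amide may lose silanol (β-elimination towards the dienamide) before the cumulene is captured. Capture by the unactivated alkyne may also be too slow, so that silyl ethers erode. In the fallback, the same cycloaddition is moved to the simplest amide and the butenolide is joined to the terpenoid afterwards.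
- Amide 11 and propyne 14 (Tf2O, collidine, then water) give 3-methylcyclobut-2-en-1-one F1.
- Baeyer–Villiger oxidation (H2O2, AcOH) turns F1 into 4-methylfuran-2(5H)-one F2.
- In parallel, enal 10 is persilylated (TBSOTf, 2,6-lutidine) to the tris-TBS enal F3.
- F2 with TBSOTf and i-Pr2NEt forms in the flask tert-butyl(dimethyl)[(4-methylfuran-2-yl)oxy]silane F4. This adds through its C5 to F3 in a vinylogous Mukaiyama aldol reaction, with silyl transfer to the new alkoxide.
- This fallback sets out from 10, 11 and 14 and comes back to the route at 18.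

Step 3. Iodine species may open the spiro-epoxide, or the alkoxy radical may undergo β-scission instead of 1,5-hydrogen transfer. The fallback uses Barton nitrite photolysis, which needs no iodine.
- Alcohol 4 is converted (NOCl, pyridine) into the 6α-nitrite F5.
- Irradiation at 365 nm in toluene, then tautomerisation of the C18 nitroso compound, gives the 18-oxime F6.
- Transoximation with aqueous glyoxylic acid gives the 6α,18-lactol F7.
- TPAP/NMO oxidises F7 to the lactone.
- This fallback sets out from 4 and comes back at 6, so compound 5 is bypassed.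

Step 11. Epoxidation of the C13=C14 alkene, conjugate attack of the peroxide on the enone or migration of the vinylic carbon may compete with the wanted oxygen insertion. The fallback installs the ring oxygen on carbon before the cycloaddition, so no peroxide meets the cyclobutenone.
- The enolate of 13 (KHMDS, −78 °C) is hydroxylated with 2-(phenylsulfonyl)-3-phenyloxaziridine to the α-hydroxy amide F8.
- F8 is capped (TMSCl, imidazole) as the α-trimethylsilyloxy amide F9.
- Under the conditions of step 10, F9 and propyne 14 give, after hydrolytic work-up with loss of the trimethylsilyl group, the 4-hydroxycyclobutenone F10.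
- Irradiation of F10 in MeCN triggers the known photochemical rearrangement of 4-hydroxycyclobutenones to furan-2(5H)-ones (electrocyclic opening to the hydroxyvinylketene, then lactonisation).
- This fallback sets out from 13 and comes back at 18.

Further compounds
F1 | step 10 | 3-methylcyclobut-2-en-1-one | CC1=CC(=O)C1
F2 | step 10 | 4-methylfuran-2(5H)-one | CC1=CC(=O)OC1
F3 | step 10 | (13E)-6α,8α,18-tris(TBS-oxy)labd-13-en-15-al | O=C/C=C(\C)CC[C@@H]1[C@@]2(C)CCC[C@@](C)(CO[Si](C)(C)C(C)(C)C)[C@@H]2[C@@H](O[Si](C)(C)C(C)(C)C)C[C@@]1(C)O[Si](C)(C)C(C)(C)C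
F4 | step 10 | tert-butyl(dimethyl)[(4-methylfuran-2-yl)oxy]silane | Cc1coc(O[Si](C)(C)C(C)(C)C)c1
F5 | step 3 | 8α,17-epoxy-13-oxo-14,15-dinorlabdan-6α-yl nitrite | CC(=O)CC[C@@H]1[C@@]2(C)CCCC(C)(C)[C@@H]2[C@@H](ON=O)C[C@]13CO3
F6 | step 3 | 8α,17-epoxy-6α-hydroxy-13-oxo-14,15-dinorlabdan-18-al oxime | CC(=O)CC[C@@H]1[C@@]2(C)CCC[C@@](C)(C=NO)[C@@H]2[C@@H](O)C[C@]13CO3
F7 | step 3 | 6α,18:8α,17-diepoxy-18-hydroxy-14,15-dinorlabdan-13-one (lactol) | CC(=O)CC[C@@H]1[C@@]2(C)CCC[C@@](C)(C(O)O4)[C@@H]2[C@@H]4C[C@]13CO3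
F8 | step 11 | α-hydroxy derivative of amide 13 | CN(C)C(=O)C(O)C(O[Si](C)(C)C(C)(C)C)/C=C(\C)CC[C@@H]1[C@@]2(C)CCC[C@@](C)(CO[Si](C)(C)C(C)(C)C)[C@@H]2[C@@H](O[Si](C)(C)C(C)(C)C)C[C@@]1(C)O[Si](C)(C)C(C)(C)C
F9 | step 11 | α-trimethylsilyloxy derivative of amide 13 | CN(C)C(=O)C(O[Si](C)(C)C)C(O[Si](C)(C)C(C)(C)C)/C=C(\C)CC[C@@H]1[C@@]2(C)CCC[C@@](C)(CO[Si](C)(C)C(C)(C)C)[C@@H]2[C@@H](O[Si](C)(C)C(C)(C)C)C[C@@]1(C)O[Si](C)(C)C(C)(C)C
F10 | step 11 | 4-hydroxy-4-[(13E)-6α,8α,15,18-tetrakis(TBS-oxy)labd-13-en-15-yl]-3-methylcyclobut-2-en-1-one | O=C1C=C(C)C1(O)C(O[Si](C)(C)C(C)(C)C)/C=C(\C)CC[C@@H]1[C@@]2(C)CCC[C@@](C)(CO[Si](C)(C)C(C)(C)C)[C@@H]2[C@@H](O[Si](C)(C)C(C)(C)C)C[C@@]1(C)O[Si](C)(C)C(C)(C)C
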